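**Plan**
1. Retrosynthetic cuts, in order: the two phenolic O–benzyl bonds and the C6–O stearoyl ester bond; the ring bond C3–C4; the ether bond O1–C5; the epoxide oxygen and the C2–vinyl bond. This leads back to O-benzylvanillin, vinylmagnesium bromide and stearoyl chloride.
2. Enabling feature: in the tetrahydrofuran ring (O1, C2 with the aryl group, C3 with the CH2O carbon C6, C4 with the benzylic CH2 carbon C7, C5), the bond C3–C4 lies between a carbon β to the C6 oxygen and a carbon carrying an arylmethyl group. An epoxide-derived β-titanoxy radical at C3 adding to the C4=C7 double bond of a cinnamyl ether leaves exactly this pattern.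
3. Forward: the aldehyde gives a racemic aryl vinyl carbinol; one part is resolved and epoxidised, the rest is transposed to the cinnamyl bromide. A Williamson coupling joins the halves through O1–C5, the single ring is closed by the titanium-mediated radical cyclisation, and stearoylation and hydrogenolysis finish.
4. Stereochemistry: C2 comes from a Sharpless kinetic resolution with D-(−)-diisopropyl tartrate. C3 and C4 are set relative to C2 in the chair-like 5-exo transition state (2,3-trans, 3,4-cis). The epoxide carbon loses its configuration in the radical and need not be controlled.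

Key step: step 5

Remark: the target is read as (2S,3R,4R), i.e. (+)-lariciresinol 9-O-stearate. O-Benzylvanillin is taken as a purchased compound (one benzylation away from vanillin). The locants O1, C2–C5, C6 and C7 defined above are used for all intermediates.

**Step 1**
Reactants: 1 4-(benzyloxy)-3-methoxybenzaldehyde (O-benzylvanillin); 2 vinylmagnesium bromide
Product: 3 rac-1-[4-(benzyloxy)-3-methoxyphenyl]prop-2-en-1-ol
Conditions: CH2=CHMgBr (1.2 equiv), THF, −20 to 0 °C; aq NH4Cl
Reagents that add atoms: vinylmagnesium bromide (2), C=C[Mg]Br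
Why: Grignard 1,2-addition of the vinyl nucleophile to the aryl aldehyde should give the racemic allylic alcohol; no control is needed here because the next step resolves it.

**Step 2**
Reactants: 3 rac-1-[4-(benzyloxy)-3-methoxyphenyl]prop-2-en-1-ol
Product: 4 (R)-[4-(benzyloxy)-3-methoxyphenyl][(2S)-oxiran-2-yl]methanol (erythro epoxy alcohol)
Conditions: Ti(OiPr)4 (0.2 equiv), D-(−)-diisopropyl tartrate (0.3 equiv), t-BuOOH (0.45 equiv), 4 Å MS, CH2Cl2, −20 °C
Reagents that add atoms: tert-butyl hydroperoxide, CC(C)(C)OO
Why: Sharpless kinetic-resolution epoxidation: with the D-(−)-tartrate the (S)-carbinol is the fast-reacting enantiomer and takes oxygen on the vinyl face that gives the erythro epoxy alcohol, so stopping below half conversion should deliver (1R,2S)-4 in high enantiomeric purity (the carbinol carbon keeps all its bonds, only its descriptor changes from S to R), while the slow (R)-alcohol stays behind, is separated and is fed into step 3.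

**Step 3**
Reactants: 3 rac-1-[4-(benzyloxy)-3-methoxyphenyl]prop-2-en-1-ol (racemic material or the (R)-alcohol recovered from step 2)
Product: 5 1-(benzyloxy)-4-[(1E)-3-bromoprop-1-en-1-yl]-2-methoxybenzene (O-benzyl coniferyl bromide)
Conditions: PBr3 (0.4 equiv), Et2O, −10 to 0 °C; used crude at once
Reagents that add atoms: phosphorus tribromide, BrP(Br)Br
Why: Allylic bromination with transposition (SN1/SN2′): the activated alcohol ionises to a p-alkoxy-stabilised allyl cation that bromide captures at the terminus, giving the conjugated (E)-cinnamyl bromide as the thermodynamic product; the carbinol stereocentre is destroyed, so either enantiomer of 3 serves.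

**Step 4**
Reactants: 4 (R)-[4-(benzyloxy)-3-methoxyphenyl][(2S)-oxiran-2-yl]methanol; 5 O-benzyl coniferyl bromide
Product: 6 (2S)-2-[(R)-[4-(benzyloxy)-3-methoxyphenyl]{[(2E)-3-[4-(benzyloxy)-3-methoxyphenyl]prop-2-en-1-yl]oxy}methyl]oxirane (erythro epoxy cinnamyl ether)
Conditions: NaH (1.1 equiv), THF–DMF, 0 °C; then 5, Bu4NI (cat.), 0 °C to rt
Reagents that add atoms: none
Why: Williamson ether synthesis: the sodium alkoxide of 4 displaces the primary allylic bromide by SN2 without touching either stereocentre, and the aprotic medium and low temperature are chosen to keep the epoxy alkoxide from Payne rearrangement.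

**Step 5**
Reactants: 6 erythro epoxy cinnamyl ether
Product: 8 di-O-benzyl-(+)-lariciresinol [(2S,3R,4R)-2-[4-(benzyloxy)-3-methoxyphenyl]-4-[4-(benzyloxy)-3-methoxybenzyl]oxolan-3-yl]methanol, via bis-titanated cyclisation adduct 7 (not isolated)
Conditions: Cp2TiCl (from Cp2TiCl2 (2.5 equiv), Zn dust, THF) added dropwise to 6 in THF, rt; then 1 M HCl, 0 °C
Reagents that add atoms: none
Why: Cp2TiCl (trivalent titanium) transfers one electron to the epoxide, whose C3–O bond breaks to leave the titanium alkoxide on C6 and the radical on the more substituted carbon C3; this is the titanocene-mediated reductive epoxide opening followed by radical cyclisation onto an alkene, a known reaction type already applied to 2-aryl-4-benzyl-tetrahydrofuran lignans. The C3 radical adds to the near alkene carbon C4 in a 5-exo-trig closure that forms C3–C4 and the ring (O1, C2, C3, C4, C5), and the resulting C7 benzylic radical is captured by a second Cp2TiCl as the benzyl–titanium species 7 (tetravalent titanium), which the acid quench protonates together with the C6 alkoxide. C2 is carried over unchanged from 4, while the epoxide stereocentre becomes the planar radical and has no influence. In the chair-like transition state the C2 aryl lies pseudo-equatorial and the titanoxymethyl arm on the radical carbon follows the 1,5-cis preference of 1-substituted hexenyl radicals, so C3 and C4 should come out 2,3-trans and 3,4-cis, that is (2S,3R,4R). The step needs ring closure to outrun reduction of the C3 radical by a second titanium centre, which would end in deoxygenation to the allyl ether; the electron-rich styrene acceptor makes closure fast, and dropwise addition of the reagent to dilute 6 keeps the reductant scarce. Benzyl ethers, methyl ethers and the arenes are inert to the reagent.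

**Step 6**
Reactants: 8 di-O-benzyl-(+)-lariciresinol; 9 stearoyl chloride
Product: 10 [(2S,3R,4R)-2-[4-(benzyloxy)-3-methoxyphenyl]-4-[4-(benzyloxy)-3-methoxybenzyl]oxolan-3-yl]methyl octadecanoate
Conditions: stearoyl chloride (1.2 equiv), Et3N, DMAP (cat.), CH2Cl2, 0 °C to rt
Reagents that add atoms: stearoyl chloride (9), CCCCCCCCCCCCCCCCCC(=O)Cl
Why: DMAP-catalysed acylation (nucleophilic catalysis) of the only free hydroxyl, a primary alcohol, by the acid chloride; no stereocentre is involved.

**Step 7**
Reactants: 10 di-O-benzyl lariciresinol stearate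
Product: 11 [(2S,3R,4R)-2-(4-hydroxy-3-methoxyphenyl)-4-(4-hydroxy-3-methoxybenzyl)oxolan-3-yl]methyl octadecanoate (CNP0168412.1)
Conditions: H2 (1 atm), 10% Pd/C, EtOAc, rt; stopped as soon as both benzyl ethers are gone
Reagents that add atoms: none
Why: Heterogeneous hydrogenolysis of the two aryl benzyl ethers over Pd/C should be much faster in neutral ethyl acetate at one atmosphere than cleavage of the ring benzylic C2–O1 bond, so a short, monitored reaction should free both phenols while the ester and the three stereocentres stay untouched.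

**Compound list**
1 | 4-(benzyloxy)-3-methoxybenzaldehyde (O-benzylvanillin) | COc1cc(C=O)ccc1OCc1ccccc1 | starting material
2 | vinylmagnesium bromide | C=C[Mg]Br | starting material
3 | rac-1-[4-(benzyloxy)-3-methoxyphenyl]prop-2-en-1-ol | OC(C=C)c1ccc(OCc2ccccc2)c(OC)c1 | intermediate
4 | (R)-[4-(benzyloxy)-3-methoxyphenyl][(2S)-oxiran-2-yl]methanol | O[C@@H]([C@@H]1CO1)c1ccc(OCc2ccccc2)c(OC)c1 | intermediate
5 | 1-(benzyloxy)-4-[(1E)-3-bromoprop-1-en-1-yl]-2-methoxybenzene | COc1cc(/C=C/CBr)ccc1OCc1ccccc1 | intermediate
6 | (2S)-2-[(R)-[4-(benzyloxy)-3-methoxyphenyl]{[(2E)-3-[4-(benzyloxy)-3-methoxyphenyl]prop-2-en-1-yl]oxy}methyl]oxirane | COc1cc(/C=C/CO[C@@H]([C@@H]2CO2)c2ccc(OCc3ccccc3)c(OC)c2)ccc1OCc1ccccc1 | intermediate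
7 | bis-titanated cyclisation adduct: the tetrahydrofuran of 8 with a chlorobis(cyclopentadienyl)titanium group (tetravalent titanium) on the C6 oxygen and another on C7, C7 configuration undefined | [CH-]1C=CC=C1.[CH-]1C=CC=C1.[CH-]1C=CC=C1.[CH-]1C=CC=C1.Cl[Ti+2]OC[C@H]1[C@@H](C([Ti+2]Cl)c2ccc(OCc3ccccc3)c(OC)c2)CO[C@@H]1c1ccc(OCc2ccccc2)c(OC)c1 | intermediate
8 | [(2S,3R,4R)-2-[4-(benzyloxy)-3-methoxyphenyl]-4-[4-(benzyloxy)-3-methoxybenzyl]oxolan-3-yl]methanol (di-O-benzyl-(+)-lariciresinol) | OC[C@H]1[C@@H](Cc2ccc(OCc3ccccc3)c(OC)c2)CO[C@@H]1c1ccc(OCc2ccccc2)c(OC)c1 | intermediate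
9 | stearoyl chloride (octadecanoyl chloride) | CCCCCCCCCCCCCCCCCC(=O)Cl | starting material
10 | [(2S,3R,4R)-2-[4-(benzyloxy)-3-methoxyphenyl]-4-[4-(benzyloxy)-3-methoxybenzyl]oxolan-3-yl]methyl octadecanoate | CCCCCCCCCCCCCCCCCC(=O)OC[C@H]1[C@@H](Cc2ccc(OCc3ccccc3)c(OC)c2)CO[C@@H]1c1ccc(OCc2ccccc2)c(OC)c1 | intermediate
11 | [(2S,3R,4R)-2-(4-hydroxy-3-methoxyphenyl)-4-(4-hydroxy-3-methoxybenzyl)oxolan-3-yl]methyl octadecanoate | CCCCCCCCCCCCCCCCCC(=O)OC[C@H]1[C@@H](Cc2ccc(O)c(OC)c2)CO[C@@H]1c1ccc(O)c(OC)c1 | target

**Step count**
Total: 7 steps. Longest linear sequence: 6 steps (1, 2, 4, 5, 6, 7); step 3 is a one-step branch from 3.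

**Steps most likely to fail**

Step 5. The C3 radical may be reduced by a second titanium centre before it cyclises, followed by loss of the titanoxy group (deoxygenation to the allyl ether), and facial control in the closure may be incomplete. Fallback, from 6 to 10: the epoxide of 6 is opened at its terminal carbon by cesium stearate (stearic acid, Cs2CO3, DMF, 80 °C) to give (2S,3R)-3-[4-(benzyloxy)-3-methoxyphenyl]-3-{[(2E)-3-[4-(benzyloxy)-3-methoxyphenyl]prop-2-en-1-yl]oxy}-2-hydroxypropyl octadecanoate F5. Its secondary hydroxyl is converted with 1,1′-thiocarbonyldiimidazole (DMAP cat., toluene, 60 °C) into the O-(imidazol-1-ylcarbonothioyl) derivative F6. Slow addition of Bu3SnH/AIBN in benzene at 80 °C then generates the same C3 radical by Barton–McCombie-type fragmentation; it closes 5-exo onto the cinnamyl alkene and the benzylic radical takes hydrogen from the tin hydride. This tin-hydride chain reaction uses no stoichiometric titanium and should give 10 directly, so the route is rejoined at 10 and steps 5 and 6 are replaced.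

Step 2. Enantiomeric purity of the epoxy alcohol may erode if the two enantiomers of this electron-rich aryl vinyl carbinol differ too little in rate, and the product may be opened by the Lewis-acidic titanium catalyst. Fallback, from 3 to 4: an enzymatic kinetic resolution (immobilised Candida antarctica lipase B, vinyl acetate, MTBE, 30 °C, taken past half conversion) acetylates the (R)-alcohol to (R)-1-[4-(benzyloxy)-3-methoxyphenyl]prop-2-en-1-yl acetate F2 and leaves (S)-1-[4-(benzyloxy)-3-methoxyphenyl]prop-2-en-1-ol F1. F1 is then epoxidised to completion under the matched conditions (Ti(OiPr)4, D-(−)-diisopropyl tartrate, t-BuOOH, CH2Cl2, −20 °C) to give 4. The enantiopurity then rests on the enzyme, and the epoxidation only has to add oxygen; its facial selectivity does not reach the target because the epoxide carbon becomes the radical in step 5.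

Step 4. The alkoxide of 4 may undergo base-induced epoxide migration (Payne rearrangement), and the labile, electron-rich cinnamyl bromide may break down before O-alkylation. Fallback, from 4 and 1 to 6: 4 is O-allylated without a free alkoxide (allyl bromide, Ag2O, CH2Cl2, rt, dark) to (2S)-2-[(R)-[4-(benzyloxy)-3-methoxyphenyl](prop-2-en-1-yloxy)methyl]oxirane F3. Aldehyde 1 is methylenated by a Wittig reaction (Ph3PCH3Br, KOtBu, THF) to 1-(benzyloxy)-4-ethenyl-2-methoxybenzene F4. Olefin cross-metathesis of F3 with excess F4 (second-generation Grubbs catalyst, CH2Cl2, 40 °C) should give the (E)-cinnamyl ether 6, where the route resumes; bromide 5 is then not needed.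

**Further compounds**
F1 | step 2 | (S)-1-[4-(benzyloxy)-3-methoxyphenyl]prop-2-en-1-ol | O[C@@H](C=C)c1ccc(OCc2ccccc2)c(OC)c1
F2 | step 2 | (R)-1-[4-(benzyloxy)-3-methoxyphenyl]prop-2-en-1-yl acetate | CC(=O)O[C@H](C=C)c1ccc(OCc2ccccc2)c(OC)c1
F3 | step 4 | (2S)-2-[(R)-[4-(benzyloxy)-3-methoxyphenyl](prop-2-en-1-yloxy)methyl]oxirane | C=CCO[C@@H]([C@@H]1CO1)c1ccc(OCc2ccccc2)c(OC)c1
F4 | step 4 | 1-(benzyloxy)-4-ethenyl-2-methoxybenzene | C=Cc1ccc(OCc2ccccc2)c(OC)c1
F5 | step 5 | (2S,3R)-3-[4-(benzyloxy)-3-methoxyphenyl]-3-{[(2E)-3-[4-(benzyloxy)-3-methoxyphenyl]prop-2-en-1-yl]oxy}-2-hydroxypropyl octadecanoate | CCCCCCCCCCCCCCCCCC(=O)OC[C@H](O)[C@H](OC/C=C/c1ccc(OCc2ccccc2)c(OC)c1)c1ccc(OCc2ccccc2)c(OC)c1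
F6 | step 5 | (2S,3R)-3-[4-(benzyloxy)-3-methoxyphenyl]-3-{[(2E)-3-[4-(benzyloxy)-3-methoxyphenyl]prop-2-en-1-yl]oxy}-2-[(1H-imidazol-1-ylcarbonothioyl)oxy]propyl octadecanoate | CCCCCCCCCCCCCCCCCC(=O)OC[C@H](OC(=S)n1ccnc1)[C@H](OC/C=C/c1ccc(OCc2ccccc2)c(OC)c1)c1ccc(OCc2ccccc2)c(OC)c1
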